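**Retrosynthetic overview**

1. The C9(Cl)–C10(OH) chlorohydrin of the oxepane is traced to the α-chloro enone 17 (C8=C9(Cl)–C10=O): catalyst-controlled ketone reduction sets C10, hydroxyl-directed hydrogenation sets C9, and the side chains are finished last (allylboration at C6, SN2 halogenations with inversion at C6 and C13, Z-enyne olefination).
2. Key disconnection: taking the CCl carbon C9 out of 17 leads to silyl enol ether 14 of a 2,6-trans-tetrahydropyran-4-one; dichlorocarbene adds across C8=C10 (new bonds C8–C9 and C9–C10) and the fused cyclopropane opens to the seven-membered ring.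
3. Enabling feature: in the oxepane ring (O1, C7–C12) the chlorine-bearing C9 lies between C8H2 and the oxygenated C10, and C10 is 1,3 to the ether carbon C12, so C9 is the retron of a chlorocarbon inserted next to the carbonyl of a pyran-4-one ring (O1, C7, C8, C10, C11, C12).
4. The pyranone comes from (S)-2-silyloxybutanal (chiral pool, C13) and 1-methoxy-3-silyloxybutadiene (Felkin control, C12); axial cuprate addition sets C7 trans and fixes the enol ether regiochemistry.
5. Ring order: dihydropyranone (step 3), then cyclopropane-fused pyran (transient), then oxepane (step 6).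

Key step: step 6

Remark: positions follow the C15 chain of the target (C1 = terminal alkyne carbon, C6 = CHCl, C7 and C12 = ether carbons, C13 = CHBr); in names every oxepane is numbered O1, C2 (= C12), C4 (= C10), C5 (= C9), C7 (= C7); all compounds marked as starting materials are assumed to be commercially available.

**Route**

Step 1
Reactants: 1 methyl (S)-2-hydroxybutanoate; 2 tert-butyldimethylsilyl chloride
Product: 3 methyl (S)-2-[(tert-butyldimethylsilyl)oxy]butanoate
Conditions: imidazole, DMF, rt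
Reagents that add atoms: tert-butyldimethylsilyl chloride, CC(C)(C)[Si](C)(C)Cl
Why: Standard silyl ether protection of a secondary alcohol; the C13 stereocentre comes from the chiral pool and the non-chelating silyl group prepares Felkin control in step 3.

Step 2
Reactants: 3 methyl (S)-2-[(tert-butyldimethylsilyl)oxy]butanoate
Product: 4 (S)-2-[(tert-butyldimethylsilyl)oxy]butanal
Conditions: i-Bu2AlH, CH2Cl2, −78 °C; aq. Rochelle salt
Reagents that add atoms: none
Why: Partial reduction of an α-silyloxy ester with i-Bu2AlH at low temperature stops at the aldehyde (stable aluminium hemiacetal) and should leave the α-centre intact.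

Step 3
Reactants: 4 (S)-2-[(tert-butyldimethylsilyl)oxy]butanal; 5 (E)-1-methoxy-3-(trimethylsilyloxy)buta-1,3-diene
Product: 7 (2R)-2-{(1S)-1-[(tert-butyldimethylsilyl)oxy]propyl}-2,3-dihydro-4H-pyran-4-one, via anti aldol adduct 6 (not isolated)
Conditions: BF3·OEt2, CH2Cl2, −78 °C; then CF3CO2H, CH2Cl2, 0 °C to rt
Reagents that add atoms: (E)-1-methoxy-3-(trimethylsilyloxy)buta-1,3-diene, CO/C=C/C(=C)O[Si](C)(C)C
Why: Hetero-Diels–Alder reaction in its stepwise Mukaiyama aldol–acid cyclisation form; with monodentate BF3 and a non-chelating silyloxy group, Felkin–Anh attack should set C12 anti to the C13 oxygen (12R).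

Step 4
Reactants: 8 4-methoxybenzyl alcohol; 9 tributyl(iodomethyl)stannane
Product: 10 tributyl{[(4-methoxybenzyl)oxy]methyl}stannane
Conditions: NaH, THF/DMF, 0 °C to rt
Reagents that add atoms: tributyl(iodomethyl)stannane, CCCC[Sn](CCCC)(CCCC)CI
Why: Williamson ether synthesis on a primary iodide gives the tin precursor of a protected hydroxymethyl anion.

Step 5
Reactants: 7 (2R)-2-{(1S)-1-[(tert-butyldimethylsilyl)oxy]propyl}-2,3-dihydro-4H-pyran-4-one; 10 tributyl{[(4-methoxybenzyl)oxy]methyl}stannane; 11 chlorotrimethylsilane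
Product: 14 tert-butyl{(1S)-1-[(2R,6R)-6-{[(4-methoxybenzyl)oxy]methyl}-4-[(trimethylsilyl)oxy]-3,6-dihydro-2H-pyran-2-yl]propoxy}dimethylsilane, via alkoxymethyllithium 12 (not isolated), via lithium dialkylcuprate 13 (not isolated)
Conditions: 10 (2.2 equiv), n-BuLi, THF, −78 °C; CuBr·SMe2 (1.1 equiv), −78 to −50 °C; Me3SiCl then 7, −78 °C; Et3N; aq. NH4Cl/NH3, pentane
Reagents that add atoms: tributyl{[(4-methoxybenzyl)oxy]methyl}stannane, CCCC[Sn](CCCC)(CCCC)COCc1ccc(OC)cc1; chlorotrimethylsilane, C[Si](C)(C)Cl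
Why: Tin–lithium exchange, cuprate formation and silyl-chloride-accelerated conjugate addition; axial attack on the half-chair anti to the C12 side chain should give the 2,6-trans ring (7R), and the enolate is trapped regiospecifically as the C8=C10 silyl enol ether.

Step 6
Reactants: 14 tert-butyl{(1S)-1-[(2R,6R)-6-{[(4-methoxybenzyl)oxy]methyl}-4-[(trimethylsilyl)oxy]-3,6-dihydro-2H-pyran-2-yl]propoxy}dimethylsilane; 15 sodium trichloroacetate
Product: 17 (2R,7R)-2-{(1S)-1-[(tert-butyldimethylsilyl)oxy]propyl}-5-chloro-7-{[(4-methoxybenzyl)oxy]methyl}-2,3-dihydrooxepin-4(7H)-one, via dichlorocyclopropane adduct 16 (not isolated)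
Conditions: Cl3CCO2Na, DME, 85 °C; then toluene, 110 °C
Reagents that add atoms: sodium trichloroacetate, [Na+].[O-]C(=O)C(Cl)(Cl)Cl
Why: On heating, sodium trichloroacetate loses CO2 and chloride to give dichlorocarbene, which adds in a concerted (2+1) cheletropic cycloaddition to the electron-rich C8=C10 silyl enol ether of 14, forming the C8–C9 and C9–C10 bonds and closing the cyclopropane of 16; at 110 °C the endo C–Cl bond ionises in concert with disrotatory electrocyclic opening of the C8–C10 bond, assisted by the siloxy oxygen, and loss of Me3SiCl from the siloxyallyl cation leaves the 2-chloro enone, so the six-membered ring has grown into the oxepane with C9 inserted and already carrying its chlorine. The closest known reaction type is the dihalocarbene ring expansion of silyl enol ethers of cyclic ketones to 2-halocycloalk-2-enones. Mode of closure: the three-membered ring closes by (2+1) cycloaddition onto an endocyclic alkene, and the seven-membered ring then arises from the fused 3-oxabicyclo[4.1.0]heptane by electrocyclic cleavage of the shared bond, not by an end-to-end cyclisation. No stereocentre is created, because both cyclopropane carbons end as sp2 centres, so the face of carbene attack does not matter and C7, C12 and C13 are not touched. The selectivity the step needs is chemoselectivity and regioselectivity: the electrophilic carbene should take the silyl enol ether, by far the most nucleophilic π bond (the anisyl ring and the ethers are poor partners), and the placing of the CCl carbon between C8 and C10, and not on the C11 side, is fixed by the enol ether regiochemistry that the conjugate addition of step 5 wrote into 14. The sense of opening (carbonyl at C10, C8=C9 alkene, chlorine kept on C9) follows from the oxygen-assisted ionisation.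

Step 7
Reactants: 17 (2R,7R)-2-{(1S)-1-[(tert-butyldimethylsilyl)oxy]propyl}-5-chloro-7-{[(4-methoxybenzyl)oxy]methyl}-2,3-dihydrooxepin-4(7H)-one
Product: 18 (2R,4S,7R)-2-{(1S)-1-[(tert-butyldimethylsilyl)oxy]propyl}-5-chloro-7-{[(4-methoxybenzyl)oxy]methyl}-2,3,4,7-tetrahydrooxepin-4-ol
Conditions: (R)-2-methyl-CBS-oxazaborolidine (20 mol %), BH3·SMe2, toluene, −40 °C; MeOH quench
Reagents that add atoms: none
Why: Corey–Bakshi–Shibata reduction, for which α-halo enones are good substrates with the halovinyl group acting as the large substituent, so the (R)-catalyst should give the 10S allylic alcohol by catalyst-controlled 1,2-reduction.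

Step 8
Reactants: 18 (2R,4S,7R)-2-{(1S)-1-[(tert-butyldimethylsilyl)oxy]propyl}-5-chloro-7-{[(4-methoxybenzyl)oxy]methyl}-2,3,4,7-tetrahydrooxepin-4-ol
Product: 19 (2R,4S,5S,7R)-2-{(1S)-1-[(tert-butyldimethylsilyl)oxy]propyl}-5-chloro-7-{[(4-methoxybenzyl)oxy]methyl}oxepan-4-ol
Conditions: H2 (1 atm), [Ir(cod)(PCy3)(py)]PF6 (5 mol %), CH2Cl2, 0 °C to rt
Reagents that add atoms: none
Why: Proposed new method: hydroxyl-directed homogeneous hydrogenation of a cyclic 2-chloroallylic alcohol; mechanistic reasoning: the C10 hydroxyl binds the cationic iridium dihydride, so both hydrogens should enter C8=C9 from the hydroxyl face and leave the C9 chlorine trans to the C10 OH (9S), while hydrometalation syn to the metal puts that chlorine anti to iridium in the ring, so syn β-chloride elimination is geometrically blocked and C–H reductive elimination should win; closest known reaction type: hydroxyl-directed hydrogenation of cyclic allylic alcohols with cationic iridium or rhodium catalysts, which has not been shown on chloroalkenes.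

Step 9
Reactants: 19 (2R,4S,5S,7R)-2-{(1S)-1-[(tert-butyldimethylsilyl)oxy]propyl}-5-chloro-7-{[(4-methoxybenzyl)oxy]methyl}oxepan-4-ol; 20 triisopropylsilyl trifluoromethanesulfonate
Product: 21 (2R,4S,5S,7R)-2-{(1S)-1-[(tert-butyldimethylsilyl)oxy]propyl}-5-chloro-7-{[(4-methoxybenzyl)oxy]methyl}-4-[(triisopropylsilyl)oxy]oxepane
Conditions: 2,6-lutidine, CH2Cl2, −78 to 0 °C
Reagents that add atoms: triisopropylsilyl trifluoromethanesulfonate, CC(C)[Si](C(C)C)(C(C)C)OS(=O)(=O)C(F)(F)F
Why: Silylation with a silyl triflate and a weak hindered base protects the C10 hydroxyl without forming an alkoxide that could close an epoxide onto C9.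

Step 10
Reactants: 21 (2R,4S,5S,7R)-2-{(1S)-1-[(tert-butyldimethylsilyl)oxy]propyl}-5-chloro-7-{[(4-methoxybenzyl)oxy]methyl}-4-[(triisopropylsilyl)oxy]oxepane
Product: 22 [(2R,4S,5S,7R)-2-{(1S)-1-[(tert-butyldimethylsilyl)oxy]propyl}-5-chloro-4-[(triisopropylsilyl)oxy]oxepan-7-yl]methanol
Conditions: DDQ, CH2Cl2/pH 7 buffer, 0 °C
Reagents that add atoms: none
Why: Oxidative cleavage of the 4-methoxybenzyl ether (electron transfer, oxocarbenium ion, hydrolysis) is orthogonal to both silyl ethers and the alkyl chloride.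

Step 11
Reactants: 22 [(2R,4S,5S,7R)-2-{(1S)-1-[(tert-butyldimethylsilyl)oxy]propyl}-5-chloro-4-[(triisopropylsilyl)oxy]oxepan-7-yl]methanol
Product: 23 (2R,4S,5S,7R)-2-{(1S)-1-[(tert-butyldimethylsilyl)oxy]propyl}-5-chloro-4-[(triisopropylsilyl)oxy]oxepane-7-carbaldehyde
Conditions: Dess–Martin periodinane, CH2Cl2, rt
Reagents that add atoms: none
Why: Dess–Martin oxidation under neutral conditions should give the α-alkoxy aldehyde without epimerising C7.

Step 12
Reactants: 23 (2R,4S,5S,7R)-2-{(1S)-1-[(tert-butyldimethylsilyl)oxy]propyl}-5-chloro-4-[(triisopropylsilyl)oxy]oxepane-7-carbaldehyde; 24 (−)-B-allyldiisopinocampheylborane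
Product: 25 (1S)-1-[(2R,4S,5S,7R)-2-{(1S)-1-[(tert-butyldimethylsilyl)oxy]propyl}-5-chloro-4-[(triisopropylsilyl)oxy]oxepan-7-yl]but-3-en-1-ol
Conditions: 24, Et2O, −78 °C; then NaOH, H2O2
Reagents that add atoms: (−)-B-allyldiisopinocampheylborane, C=CCB([C@@H]1C[C@@H]2C[C@H]([C@H]1C)C2(C)C)[C@@H]1C[C@@H]2C[C@H]([C@H]1C)C2(C)C
Why: Brown allylboration through a chair transition state; the reagent derived from (+)-α-pinene attacks the Si face of the aldehyde, which is matched with the Felkin preference of the α-alkoxy aldehyde and should set C6 as 6S.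

Step 13
Reactants: 25 (1S)-1-[(2R,4S,5S,7R)-2-{(1S)-1-[(tert-butyldimethylsilyl)oxy]propyl}-5-chloro-4-[(triisopropylsilyl)oxy]oxepan-7-yl]but-3-en-1-ol; 26 carbon tetrachloride
Product: 27 (2R,4S,5S,7R)-2-{(1S)-1-[(tert-butyldimethylsilyl)oxy]propyl}-5-chloro-7-[(1R)-1-chlorobut-3-en-1-yl]-4-[(triisopropylsilyl)oxy]oxepane
Conditions: CCl4, P(n-C8H17)3, toluene, 70 °C
Reagents that add atoms: carbon tetrachloride, ClC(Cl)(Cl)Cl
Why: Appel reaction, in which chloride displaces the alkoxyphosphonium group by SN2 and inverts C6 to the 6R chloride.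

Step 14
Reactants: 27 (2R,4S,5S,7R)-2-{(1S)-1-[(tert-butyldimethylsilyl)oxy]propyl}-5-chloro-7-[(1R)-1-chlorobut-3-en-1-yl]-4-[(triisopropylsilyl)oxy]oxepane
Product: 28 (1S)-1-[(2R,4S,5S,7R)-5-chloro-7-[(1R)-1-chlorobut-3-en-1-yl]-4-[(triisopropylsilyl)oxy]oxepan-2-yl]propan-1-ol
Conditions: HF·pyridine, pyridine, THF, 0 °C to rt
Reagents that add atoms: none
Why: Fluoride desilylation should remove the tert-butyldimethylsilyl ether well before the more hindered triisopropylsilyl ether at C10.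

Step 15
Reactants: 28 (1S)-1-[(2R,4S,5S,7R)-5-chloro-7-[(1R)-1-chlorobut-3-en-1-yl]-4-[(triisopropylsilyl)oxy]oxepan-2-yl]propan-1-ol; 29 carbon tetrabromide
Product: 30 (2R,4S,5S,7R)-2-[(1R)-1-bromopropyl]-5-chloro-7-[(1R)-1-chlorobut-3-en-1-yl]-4-[(triisopropylsilyl)oxy]oxepane
Conditions: CBr4, P(n-C8H17)3, toluene, 70 °C
Reagents that add atoms: carbon tetrabromide, BrC(Br)(Br)Br
Why: Appel bromination with SN2 inversion turns the 13S alcohol into the 13R bromide, the usual way to the bromopropyl terminus of Laurencia ethers.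

Step 16
Reactants: 30 (2R,4S,5S,7R)-2-[(1R)-1-bromopropyl]-5-chloro-7-[(1R)-1-chlorobut-3-en-1-yl]-4-[(triisopropylsilyl)oxy]oxepane; 31 ozone
Product: 33 (3R)-3-[(2R,4S,5S,7R)-2-[(1R)-1-bromopropyl]-5-chloro-4-[(triisopropylsilyl)oxy]oxepan-7-yl]-3-chloropropanal, via secondary ozonide 32 (not isolated)
Conditions: O3, CH2Cl2, −78 °C; then PPh3, −78 °C to rt
Reagents that add atoms: ozone, [O-][O+]=O
Why: Ozonolysis with reductive work-up cleaves the only alkene to the C4 aldehyde while the halides and the silyl ether stay inert.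

Step 17
Reactants: 33 (3R)-3-[(2R,4S,5S,7R)-2-[(1R)-1-bromopropyl]-5-chloro-4-[(triisopropylsilyl)oxy]oxepan-7-yl]-3-chloropropanal; 34 1,3-bis(triisopropylsilyl)propyne
Product: 35 (2R,4S,5S,7R)-2-[(1R)-1-bromopropyl]-5-chloro-7-[(1R,3Z)-1-chloro-6-(triisopropylsilyl)hex-3-en-5-yn-1-yl]-4-[(triisopropylsilyl)oxy]oxepane
Conditions: 34, n-BuLi, THF, −78 to −20 °C; then 33, −78 °C to rt; H2O
Reagents that add atoms: 1,3-bis(triisopropylsilyl)propyne, CC(C)[Si](C(C)C)(C(C)C)CC#C[Si](C(C)C)(C(C)C)C(C)C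
Why: Peterson olefination with the lithiated bis-silylpropyne, a Z-selective enyne synthesis in which the bulky silyl groups steer the addition–elimination, and fast carbonyl addition at −78 °C should outrun loss of HCl from the β-chloro aldehyde.

Step 18
Reactants: 35 (2R,4S,5S,7R)-2-[(1R)-1-bromopropyl]-5-chloro-7-[(1R,3Z)-1-chloro-6-(triisopropylsilyl)hex-3-en-5-yn-1-yl]-4-[(triisopropylsilyl)oxy]oxepane
Product: 36 (2R,4S,5S,7R)-2-[(1R)-1-bromopropyl]-5-chloro-7-[(1R,3Z)-1-chlorohex-3-en-5-yn-1-yl]oxepan-4-ol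
Conditions: Bu4NF, AcOH, THF, 0 °C to rt
Reagents that add atoms: none
Why: Fluoride desilylation cleaves the alkynyl C–Si bond and the silyl ether in one operation, and the acetic acid buffer should keep the freed C10 alkoxide from closing an epoxide onto C9.

**Compound list**

1 | methyl (S)-2-hydroxybutanoate | CC[C@H](O)C(=O)OC | starting material
2 | tert-butyldimethylsilyl chloride | CC(C)(C)[Si](C)(C)Cl | starting material
3 | methyl (S)-2-[(tert-butyldimethylsilyl)oxy]butanoate | CC[C@H](O[Si](C)(C)C(C)(C)C)C(=O)OC | intermediate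
4 | (S)-2-[(tert-butyldimethylsilyl)oxy]butanal | CC[C@H](O[Si](C)(C)C(C)(C)C)C=O | intermediate
5 | (E)-1-methoxy-3-(trimethylsilyloxy)buta-1,3-diene | CO/C=C/C(=C)O[Si](C)(C)C | starting material
6 | (1E,5R,6S)-6-[(tert-butyldimethylsilyl)oxy]-5-hydroxy-1-methoxyoct-1-en-3-one (anti aldol adduct) | CO/C=C/C(=O)C[C@H]([C@@H](O[Si](C)(C)C(C)(C)C)CC)O | intermediate
7 | (2R)-2-{(1S)-1-[(tert-butyldimethylsilyl)oxy]propyl}-2,3-dihydro-4H-pyran-4-one | O=C1C[C@H]([C@@H](O[Si](C)(C)C(C)(C)C)CC)OC=C1 | intermediate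
8 | 4-methoxybenzyl alcohol | COc1ccc(CO)cc1 | starting material
9 | tributyl(iodomethyl)stannane | CCCC[Sn](CCCC)(CCCC)CI | starting material
10 | tributyl{[(4-methoxybenzyl)oxy]methyl}stannane | CCCC[Sn](CCCC)(CCCC)COCc1ccc(OC)cc1 | intermediate
11 | chlorotrimethylsilane | C[Si](C)(C)Cl | starting material
12 | {[(4-methoxybenzyl)oxy]methyl}lithium | [Li]COCc1ccc(OC)cc1 | intermediate
13 | lithium bis{[(4-methoxybenzyl)oxy]methyl}cuprate | [Li+].COc1ccc(COC[Cu-]COCc2ccc(OC)cc2)cc1 | intermediate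
14 | tert-butyl{(1S)-1-[(2R,6R)-6-{[(4-methoxybenzyl)oxy]methyl}-4-[(trimethylsilyl)oxy]-3,6-dihydro-2H-pyran-2-yl]propoxy}dimethylsilane (2,6-trans) | COc1ccc(COC[C@H]2C=C(O[Si](C)(C)C)C[C@H]([C@@H](O[Si](C)(C)C(C)(C)C)CC)O2)cc1 | intermediate
15 | sodium trichloroacetate | [Na+].[O-]C(=O)C(Cl)(Cl)Cl | starting material
16 | 7,7-dichloro-3-oxabicyclo[4.1.0]heptane with 6-trimethylsilyloxy, 2-[(4-methoxybenzyl)oxy]methyl and 4-[(1S)-1-(tert-butyldimethylsilyloxy)propyl] groups (cis-fused; carbene on the face anti to the C7 substituent; the other face would converge) | COc1ccc(COC[C@H]2[C@@H]3C(Cl)(Cl)[C@]3(O[Si](C)(C)C)C[C@H]([C@@H](O[Si](C)(C)C(C)(C)C)CC)O2)cc1 | intermediate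
17 | (2R,7R)-2-{(1S)-1-[(tert-butyldimethylsilyl)oxy]propyl}-5-chloro-7-{[(4-methoxybenzyl)oxy]methyl}-2,3-dihydrooxepin-4(7H)-one | COc1ccc(COC[C@H]2C=C(Cl)C(=O)C[C@H]([C@@H](O[Si](C)(C)C(C)(C)C)CC)O2)cc1 | intermediate
18 | (2R,4S,7R)-2-{(1S)-1-[(tert-butyldimethylsilyl)oxy]propyl}-5-chloro-7-{[(4-methoxybenzyl)oxy]methyl}-2,3,4,7-tetrahydrooxepin-4-ol | COc1ccc(COC[C@H]2C=C(Cl)[C@@H](O)C[C@H]([C@@H](O[Si](C)(C)C(C)(C)C)CC)O2)cc1 | intermediate
19 | (2R,4S,5S,7R)-2-{(1S)-1-[(tert-butyldimethylsilyl)oxy]propyl}-5-chloro-7-{[(4-methoxybenzyl)oxy]methyl}oxepan-4-ol | COc1ccc(COC[C@H]2C[C@H](Cl)[C@@H](O)C[C@H]([C@@H](O[Si](C)(C)C(C)(C)C)CC)O2)cc1 | intermediate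
20 | triisopropylsilyl trifluoromethanesulfonate | CC(C)[Si](C(C)C)(C(C)C)OS(=O)(=O)C(F)(F)F | starting material
21 | (2R,4S,5S,7R)-2-{(1S)-1-[(tert-butyldimethylsilyl)oxy]propyl}-5-chloro-7-{[(4-methoxybenzyl)oxy]methyl}-4-[(triisopropylsilyl)oxy]oxepane | COc1ccc(COC[C@H]2C[C@H](Cl)[C@@H](O[Si](C(C)C)(C(C)C)C(C)C)C[C@H]([C@@H](O[Si](C)(C)C(C)(C)C)CC)O2)cc1 | intermediate
22 | [(2R,4S,5S,7R)-2-{(1S)-1-[(tert-butyldimethylsilyl)oxy]propyl}-5-chloro-4-[(triisopropylsilyl)oxy]oxepan-7-yl]methanol | OC[C@H]1C[C@H](Cl)[C@@H](O[Si](C(C)C)(C(C)C)C(C)C)C[C@H]([C@@H](O[Si](C)(C)C(C)(C)C)CC)O1 | intermediate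
23 | (2R,4S,5S,7R)-2-{(1S)-1-[(tert-butyldimethylsilyl)oxy]propyl}-5-chloro-4-[(triisopropylsilyl)oxy]oxepane-7-carbaldehyde | O=C[C@H]1C[C@H](Cl)[C@@H](O[Si](C(C)C)(C(C)C)C(C)C)C[C@H]([C@@H](O[Si](C)(C)C(C)(C)C)CC)O1 | intermediate
24 | (−)-B-allyldiisopinocampheylborane (from (+)-α-pinene) | C=CCB([C@@H]1C[C@@H]2C[C@H]([C@H]1C)C2(C)C)[C@@H]1C[C@@H]2C[C@H]([C@H]1C)C2(C)C | starting material
25 | (1S)-1-[(2R,4S,5S,7R)-2-{(1S)-1-[(tert-butyldimethylsilyl)oxy]propyl}-5-chloro-4-[(triisopropylsilyl)oxy]oxepan-7-yl]but-3-en-1-ol | C=CC[C@H](O)[C@H]1C[C@H](Cl)[C@@H](O[Si](C(C)C)(C(C)C)C(C)C)C[C@H]([C@@H](O[Si](C)(C)C(C)(C)C)CC)O1 | intermediate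
26 | carbon tetrachloride | ClC(Cl)(Cl)Cl | starting material
27 | (2R,4S,5S,7R)-2-{(1S)-1-[(tert-butyldimethylsilyl)oxy]propyl}-5-chloro-7-[(1R)-1-chlorobut-3-en-1-yl]-4-[(triisopropylsilyl)oxy]oxepane | C=CC[C@@H](Cl)[C@H]1C[C@H](Cl)[C@@H](O[Si](C(C)C)(C(C)C)C(C)C)C[C@H]([C@@H](O[Si](C)(C)C(C)(C)C)CC)O1 | intermediate
28 | (1S)-1-[(2R,4S,5S,7R)-5-chloro-7-[(1R)-1-chlorobut-3-en-1-yl]-4-[(triisopropylsilyl)oxy]oxepan-2-yl]propan-1-ol | C=CC[C@@H](Cl)[C@H]1C[C@H](Cl)[C@@H](O[Si](C(C)C)(C(C)C)C(C)C)C[C@H]([C@@H](O)CC)O1 | intermediate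
29 | carbon tetrabromide | BrC(Br)(Br)Br | starting material
30 | (2R,4S,5S,7R)-2-[(1R)-1-bromopropyl]-5-chloro-7-[(1R)-1-chlorobut-3-en-1-yl]-4-[(triisopropylsilyl)oxy]oxepane | C=CC[C@@H](Cl)[C@H]1C[C@H](Cl)[C@@H](O[Si](C(C)C)(C(C)C)C(C)C)C[C@H]([C@H](Br)CC)O1 | intermediate
31 | ozone | [O-][O+]=O | starting material
32 | secondary ozonide of 30 (1,2,4-trioxolane at the former C=C; mixture of epimers at the trioxolane carbon) | C1OC(C[C@@H](Cl)[C@H]2C[C@H](Cl)[C@@H](O[Si](C(C)C)(C(C)C)C(C)C)C[C@H]([C@H](Br)CC)O2)OO1 | intermediate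
33 | (3R)-3-[(2R,4S,5S,7R)-2-[(1R)-1-bromopropyl]-5-chloro-4-[(triisopropylsilyl)oxy]oxepan-7-yl]-3-chloropropanal | O=CC[C@@H](Cl)[C@H]1C[C@H](Cl)[C@@H](O[Si](C(C)C)(C(C)C)C(C)C)C[C@H]([C@H](Br)CC)O1 | intermediate
34 | 1,3-bis(triisopropylsilyl)propyne | CC(C)[Si](C(C)C)(C(C)C)CC#C[Si](C(C)C)(C(C)C)C(C)C | starting material
35 | (2R,4S,5S,7R)-2-[(1R)-1-bromopropyl]-5-chloro-7-[(1R,3Z)-1-chloro-6-(triisopropylsilyl)hex-3-en-5-yn-1-yl]-4-[(triisopropylsilyl)oxy]oxepane | CC(C)[Si](C(C)C)(C(C)C)C#C/C=C\C[C@@H](Cl)[C@H]1C[C@H](Cl)[C@@H](O[Si](C(C)C)(C(C)C)C(C)C)C[C@H]([C@H](Br)CC)O1 | intermediate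
36 | (2R,4S,5S,7R)-2-[(1R)-1-bromopropyl]-5-chloro-7-[(1R,3Z)-1-chlorohex-3-en-5-yn-1-yl]oxepan-4-ol | C#C/C=C\C[C@@H](Cl)[C@H]1C[C@H](Cl)[C@@H](O)C[C@H]([C@H](Br)CC)O1 | target

**Step count and risks**

Total: 18 steps. Longest linear sequence: 17 steps (steps 1–3 and 5–18, from 1 to 36); step 4 is a one-step side branch.

Most likely to fail, step 8: the vinylic chlorine may be lost during hydrogenation (β-chloride elimination or C–Cl hydrogenolysis at the metal), or the cationic catalyst may isomerise the allylic alcohol to the ketone before hydrogen is delivered.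

Second, step 6: the trimethylsilyl enol ether may be cleaved before the carbene is generated, the carbene may be consumed by side reactions at 85 °C, or the dichlorocyclopropane may resist thermal opening. Fallback: the carbon is inserted as CH2 and chlorinated afterwards. Setting out from 14, Furukawa-modified Simmons–Smith cyclopropanation (Et2Zn, CH2I2, CH2Cl2) would give the siloxycyclopropane, 3-oxabicyclo[4.1.0]heptane F1. FeCl3 in DMF followed by NaOAc in MeOH (oxidative ring expansion, then loss of HCl) would give the chlorine-free (2R,7R)-2,3-dihydrooxepin-4(7H)-one F2. Dichlorination–dehydrochlorination of the enone with PhICl2 and pyridine in CH2Cl2 would put chlorine on C9 and come back to the route at 17.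

Third, step 17: the β-chloro aldehyde may lose HCl (E1cB) under the basic organolithium, and the Z selectivity of the olefination may erode. Fallback: the aldehyde is avoided altogether by Z-selective cross-metathesis of conjugated enynes. Setting out from alkene 30, reaction with (but-3-en-1-yn-1-yl)triisopropylsilane (C=CC#C[Si](C(C)C)(C(C)C)C(C)C) and RuCl2(=CHPh)(PCy3)(H2IMes) (second-generation Grubbs catalyst) in benzene at 60 °C should give the (Z)-enyne directly. It comes back to the route at 35 and replaces steps 16 and 17; it makes no new compound (F0).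

**Further compounds**

F1 | step 6 | 3-oxabicyclo[4.1.0]heptane with 6-trimethylsilyloxy, 2-[(4-methoxybenzyl)oxy]methyl and 4-[(1S)-1-(tert-butyldimethylsilyloxy)propyl] groups (cis-fused siloxycyclopropane, CH2 on the face anti to the C7 substituent) | COc1ccc(COC[C@H]2[C@@H]3C[C@]3(O[Si](C)(C)C)C[C@H]([C@@H](O[Si](C)(C)C(C)(C)C)CC)O2)cc1
F2 | step 6 | (2R,7R)-2-{(1S)-1-[(tert-butyldimethylsilyl)oxy]propyl}-7-{[(4-methoxybenzyl)oxy]methyl}-2,3-dihydrooxepin-4(7H)-one | COc1ccc(COC[C@H]2C=CC(=O)C[C@H]([C@@H](O[Si](C)(C)C(C)(C)C)CC)O2)cc1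
F0 | step 17 | none | none
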